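**Retrosynthetic overview**

1. The target should arise by one global hydrogenolysis of a tribenzyl-protected ketone (benzyl ester on ring A, the vanillate ring; benzyl ether on the phenol of ring B, the syringyl ring; benzyl ether on the primary alcohol).
2. Key disconnection: the bond between the ketone carbon and ring carbon C1 of the 4-hydroxy-3,5-dimethoxyphenyl ring (ring B), made by nickel-catalysed reductive cross-electrophile coupling of an S-2-pyridyl thioester with an aryl bromide, a union of two electrophilic carbons by polarity reversal at nickel.
3. Enabling feature: the ketone carbon is an acyl carbon whose only other neighbour is the base-labile CH stereocentre bearing the O-aryl group, and ring B carbon C1 lies para to the phenol oxygen between two unsubstituted CH positions (C2 and C6). The acyl carbon can therefore enter as a chelating thioester and C1 as an unhindered C–Br bond, and the union needs neither base nor a carbanion.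
4. The (S)-stereocentre is built before the coupling: O-benzyl-D-serine gives the (R)-α-hydroxy acid (diazotisation, retention), then Mitsunobu etherification with benzyl vanillate (inversion).
5. No ring is formed in the route; ring A comes from vanillic acid and ring B from 4-bromo-2,6-dimethoxyphenol, so there is no order of ring formation.

Key step: step 8

Assumption (remark on the chemistry): the stereocentre is (S) by CIP analysis of the given SMILES; it is taken to be configurationally stable under neutral conditions but labile to base, so every step after its formation avoids strong base.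

**Route**

Step 1
Reactants: 1 vanillic acid (4-hydroxy-3-methoxybenzoic acid)
Product: 2 benzyl 4-hydroxy-3-methoxybenzoate (benzyl vanillate)
Conditions: BnBr, KHCO3, DMF, 40 °C
Reagents that add atoms: benzyl bromide, BrCc1ccccc1
Why: SN2 O-alkylation of the carboxylate under bicarbonate, a base too weak to deprotonate the phenol appreciably, should give the benzyl ester chemoselectively.

Step 2
Reactants: 3 O-benzyl-D-serine ((2R)-2-amino-3-(benzyloxy)propanoic acid)
Product: 4 (2R)-3-(benzyloxy)-2-hydroxypropanoic acid
Conditions: NaNO2, aq. H2SO4, 0 °C to rt
Reagents that add atoms: water, O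
Why: Diazotisation of the α-amino acid and hydrolysis should proceed with net retention (double inversion through participation of the neighbouring carboxylate), so the (R)-configuration of D-serine is carried into the α-hydroxy acid.

Step 3
Reactants: 4 (2R)-3-(benzyloxy)-2-hydroxypropanoic acid
Product: 5 allyl (2R)-3-(benzyloxy)-2-hydroxypropanoate
Conditions: allyl bromide, KHCO3, DMF, rt
Reagents that add atoms: allyl bromide, C=CCBr
Why: Chemoselective SN2 O-alkylation of the carboxylate leaves the secondary alcohol free and installs an ester that can later be removed without touching the benzyl ester.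

Step 4
Reactants: 5 allyl (2R)-3-(benzyloxy)-2-hydroxypropanoate; 2 benzyl 4-hydroxy-3-methoxybenzoate
Product: 6 benzyl 4-{[(2S)-1-(allyloxy)-3-(benzyloxy)-1-oxopropan-2-yl]oxy}-3-methoxybenzoate
Conditions: PPh3, DIAD, THF, 0 °C to rt
Reagents that add atoms: none
Why: In this Mitsunobu etherification the acidic phenol of 2 should displace the alkoxyphosphonium-activated α-hydroxy ester by SN2 with clean inversion, which sets the (S)-configured aryl ether stereocentre of the target.

Step 5
Reactants: 6 benzyl 4-{[(2S)-1-(allyloxy)-3-(benzyloxy)-1-oxopropan-2-yl]oxy}-3-methoxybenzoate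
Product: 7 (2S)-3-(benzyloxy)-2-{4-[(benzyloxy)carbonyl]-2-methoxyphenoxy}propanoic acid
Conditions: Pd(PPh3)4 (cat.), morpholine, THF, rt; dilute citric acid work-up
Reagents that add atoms: none
Why: In this Tsuji–Trost deallylation zerovalent palladium ionises only the allyl ester to a π-allyl complex that morpholine captures, under conditions too mild to cleave the benzyl ester or to enolise the α-aryloxy acid.

Step 6
Reactants: 7 (2S)-3-(benzyloxy)-2-{4-[(benzyloxy)carbonyl]-2-methoxyphenoxy}propanoic acid
Product: 8 S-(pyridin-2-yl) (2S)-3-(benzyloxy)-2-{4-[(benzyloxy)carbonyl]-2-methoxyphenoxy}propanethioate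
Conditions: 2,2'-dipyridyl disulfide, PPh3, CH2Cl2, rt
Reagents that add atoms: 2,2'-dipyridyl disulfide, c1ccc(SSc2ccccn2)nc1
Why: The Mukaiyama redox condensation should convert the acid into the S-2-pyridyl thioester under neutral conditions, with no base present to epimerise the α-centre.

Step 7
Reactants: 9 4-bromo-2,6-dimethoxyphenol
Product: 10 2-(benzyloxy)-5-bromo-1,3-dimethoxybenzene
Conditions: BnBr, K2CO3, DMF, 60 °C
Reagents that add atoms: benzyl bromide, BrCc1ccccc1
Why: A Williamson ether synthesis on the acidic 2,6-dimethoxyphenol masks the phenol as a benzyl ether that falls in the final hydrogenolysis.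

Step 8
Reactants: 8 S-(pyridin-2-yl) (2S)-3-(benzyloxy)-2-{4-[(benzyloxy)carbonyl]-2-methoxyphenoxy}propanethioate; 10 2-(benzyloxy)-5-bromo-1,3-dimethoxybenzene
Product: 11 benzyl 4-{[(2S)-3-(benzyloxy)-1-[4-(benzyloxy)-3,5-dimethoxyphenyl]-1-oxopropan-2-yl]oxy}-3-methoxybenzoate
Conditions: NiBr2(DME) (cat.), 4,4'-di-tert-butyl-2,2'-bipyridine (dtbbpy, cat.), Zn powder, NaI (cat.), DMA, 25 °C
Reagents that add atoms: none
Why: Zerovalent nickel ligated by dtbbpy should insert into the C–Br bond of 10 and, after one-electron reduction by zinc to monovalent aryl nickel, into the N,S-chelation-activated C(acyl)–S bond of 8 (the two oxidative additions may also occur in the opposite order), and the trivalent acyl(aryl)nickel species then reductively eliminates ketone 11 while zinc returns nickel to the zerovalent state. The closest known reaction type is the nickel-catalysed reductive cross-electrophile ketone synthesis from S-2-pyridyl thioesters or other activated acyl donors and organic halides, a union of two electrophilic carbons that needs no preformed organometallic reagent. No ring is closed and no new stereocentre is formed; the existing (S)-centre should be carried through unchanged because the medium holds no base stronger than a zinc thiolate and the acyl nickel species is not expected to enolise, by analogy with α-amino acid thioesters in this reaction type. The step needs cross-coupling over homocoupling, which the different activation modes of the two partners should secure (a chelating thioester against an aryl bromide whose reacting carbon is flanked by two unsubstituted ring CH positions), and it needs chemoselectivity over the benzyl ester and the aryl and benzyl ether C–O bonds, which are inert to nickel at 25 °C. Decarbonylation of the α-aryloxy acyl nickel should be outrun by reductive elimination at this temperature.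

Step 9
Reactants: 11 benzyl 4-{[(2S)-3-(benzyloxy)-1-[4-(benzyloxy)-3,5-dimethoxyphenyl]-1-oxopropan-2-yl]oxy}-3-methoxybenzoate
Product: 12 4-{[(2S)-3-hydroxy-1-(4-hydroxy-3,5-dimethoxyphenyl)-1-oxopropan-2-yl]oxy}-3-methoxybenzoic acid (CNP0507417.2)
Conditions: H2 (1 atm), 10% Pd/C, EtOAc/EtOH, rt
Reagents that add atoms: none
Why: Heterogeneous catalytic hydrogenolysis should cleave the benzyl ester, the aryl benzyl ether and the alkyl benzyl ether in one neutral operation, leaving the electron-rich aryl ketone and the labile α-stereocentre untouched at ambient temperature and pressure.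

**Compound list**

1 | vanillic acid (4-hydroxy-3-methoxybenzoic acid) | COc1cc(C(=O)O)ccc1O | starting material
2 | benzyl 4-hydroxy-3-methoxybenzoate | COc1cc(C(=O)OCc2ccccc2)ccc1O | intermediate
3 | O-benzyl-D-serine, (2R)-2-amino-3-(benzyloxy)propanoic acid | N[C@H](COCc1ccccc1)C(=O)O | starting material
4 | (2R)-3-(benzyloxy)-2-hydroxypropanoic acid | O[C@H](COCc1ccccc1)C(=O)O | intermediate
5 | allyl (2R)-3-(benzyloxy)-2-hydroxypropanoate | O[C@H](COCc1ccccc1)C(=O)OCC=C | intermediate
6 | benzyl 4-{[(2S)-1-(allyloxy)-3-(benzyloxy)-1-oxopropan-2-yl]oxy}-3-methoxybenzoate | COc1cc(C(=O)OCc2ccccc2)ccc1O[C@@H](COCc1ccccc1)C(=O)OCC=C | intermediate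
7 | (2S)-3-(benzyloxy)-2-{4-[(benzyloxy)carbonyl]-2-methoxyphenoxy}propanoic acid | COc1cc(C(=O)OCc2ccccc2)ccc1O[C@@H](COCc1ccccc1)C(=O)O | intermediate
8 | S-(pyridin-2-yl) (2S)-3-(benzyloxy)-2-{4-[(benzyloxy)carbonyl]-2-methoxyphenoxy}propanethioate | COc1cc(C(=O)OCc2ccccc2)ccc1O[C@@H](COCc1ccccc1)C(=O)Sc1ccccn1 | intermediate
9 | 4-bromo-2,6-dimethoxyphenol | COc1cc(Br)cc(OC)c1O | starting material
10 | 2-(benzyloxy)-5-bromo-1,3-dimethoxybenzene | COc1cc(Br)cc(OC)c1OCc1ccccc1 | intermediate
11 | benzyl 4-{[(2S)-3-(benzyloxy)-1-[4-(benzyloxy)-3,5-dimethoxyphenyl]-1-oxopropan-2-yl]oxy}-3-methoxybenzoate | COc1cc(C(=O)OCc2ccccc2)ccc1O[C@@H](COCc1ccccc1)C(=O)c1cc(OC)c(OCc2ccccc2)c(OC)c1 | intermediate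
12 | 4-{[(2S)-3-hydroxy-1-(4-hydroxy-3,5-dimethoxyphenyl)-1-oxopropan-2-yl]oxy}-3-methoxybenzoic acid | COc1cc(C(=O)O)ccc1O[C@@H](CO)C(=O)c1cc(OC)c(O)c(OC)c1 | target

**Step count and risks**

Total step count: 9. Longest linear sequence: 7 steps (steps 2, 3, 4, 5, 6, 8 and 9, from O-benzyl-D-serine).

Steps most likely to fail:

Step 8 (key coupling). The coupling may be eroded by homocoupling or reductive dehalogenation of the aryl bromide, by decarbonylation at acyl nickel, or by zinc-salt-promoted epimerisation or β-elimination of benzyl alcohol in the product. The fallback returns to the classical polarity, an aryl nucleophile adding to the acyl electrophile. It sets out from 10 and 8: bromide 10 is converted with Mg turnings (LiCl, THF) into [4-(benzyloxy)-3,5-dimethoxyphenyl]magnesium bromide F1. F1 is added at −78 °C to thioester 8 in THF, the known ketone synthesis from S-2-pyridyl thioesters and Grignard reagents. The chelating thioester should be consumed faster than the benzyl ester is attacked and faster than α-deprotonation occurs, and aqueous NH4Cl quench at low temperature brings the route back at 11.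

Step 9 (global debenzylation). Over-reduction of the aryl ketone or reductive scission of the α-aryloxy C–O bond may compete with the slow cleavage of the primary alkyl benzyl ether. The fallback replaces reduction by a Lewis-acid dealkylation. It sets out from 11 and treats it with BCl3 and pentamethylbenzene (a non-basic benzyl cation scavenger) in CH2Cl2 at −78 °C, followed by a methanol quench. This should remove all three benzyl groups without a reductant and without touching the methyl ethers, and it comes back to the route directly at 12 with no new compound on its way.

Step 4 (Mitsunobu etherification). Displacement at the secondary carbinol next to the ester may be sluggish, with competing alkylation of the reduced azodicarboxylate or partial erosion of the inversion. The fallback separates activation from displacement. It sets out from 5, which is converted with Tf2O and 2,6-lutidine (CH2Cl2, −78 °C) into allyl (2R)-3-(benzyloxy)-2-{[(trifluoromethyl)sulfonyl]oxy}propanoate F2. The triflate is then displaced by phenol 2 with K2CO3 in MeCN at 0 °C in an SN2 reaction with inversion, and the route is rejoined at 6.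

Further compounds
F1 | step 8 | [4-(benzyloxy)-3,5-dimethoxyphenyl]magnesium bromide | COc1cc([Mg]Br)cc(OC)c1OCc1ccccc1
F0 | step 9 | none | none
F2 | step 4 | allyl (2R)-3-(benzyloxy)-2-{[(trifluoromethyl)sulfonyl]oxy}propanoate | FC(F)(F)S(=O)(=O)O[C@H](COCc1ccccc1)C(=O)OCC=C
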